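The constants used here were chosen freely; the run is a simulation.

**The trap.** Vanished substrate does not mean a finished run. By my hand reckoning, substrate in ochre opens with a time of 0.583 h, but that makes open intermediate, not target. The flask to watch is the one holding open intermediate.

common to all: free catalyst 0.50 mM; second catalyst 5.0 mM; added ligand 0.42 mM; time 12 h

|  | substrate | partner | remark |
|---|---|---|---|
| blue | 0.10 M (fed, over 2.5 h) | 0.100 M | all else is in the flask from the start; the feed brings no volume worth counting |
| grey | 0.10 M (in portions, 3, over 10 h) | 0.100 M | first portion at the start, last at 10 h |
| green | 0.10 M | 0.100 M (fed, over 10 h) | all else is in the flask from the start; the feed brings no volume worth counting |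
| ochre | 0.10 M | 0.100 M | everything together at the start |
| violet | 0.10 M (fed, over 10 h) | 0.100 M | all else is in the flask from the start; the feed brings no volume worth counting |

    substrate + open intermediate → side product (k1 = 3.10 /M/h)
    second catalyst + open intermediate ⇌ catalyst intermediate (K2 = 1.5 /M, k2 = 33.9 /M/h)
    partner + catalyst intermediate → second catalyst + target (k3 = 1430 /M/h)
    substrate + free catalyst → free catalyst + open intermediate (k4 = 4760 /M/h)
    free catalyst + added ligand ⇌ idle complex (K5 = 920 /M, k5 = 2570 /M/h)
    2 substrate → homo dimer (k6 = 0.00166 /M/h)

* which flask leads in amount of target, in percent of the substrate charged ("all alike" within 1.5 percentage points) (blue / grey / green / ochre / violet / all alike)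
* how much target is there at the end, in percent of the substrate charged: blue
* how much target is there at the end, in percent of the substrate charged: grey
* how much target is there at the end, in percent of the substrate charged: green
* how much target is there at the end, in percent of the substrate charged: ochre
* how much target is there at the end, in percent of the substrate charged: violet

- percent here means substrate units held: one homo dimer or side product counts as two
- a step written with two of one species runs at k times the square of its concentration and takes two of it each time
- run time (blue): 12 h

**The clock.** I freeze second catalyst at its charge, since I reckon the share held as catalyst intermediate at about 2.05%. Capture of open intermediate is then pseudo-first-order, at 0.170 /h. Partner takes 86.4% of what is caught, because its 143 /h beats the way back at 22.6 /h. The product is 0.146 /h. Its inverse, 6.83 h, is the mean wait of open intermediate before it becomes target, with partner at its charge: the capture clock. A portion keeps the fraction exp(−age/clock) uncaptured. What remains gives a ceiling on target, with side product not yet counted.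

**Added ligand.** It touches opening, and opening is quicker than capture. I expect little from it.

**Substrate feed.** Ochre's substrate ages the full 12 h, so its ceiling is 82.7%. Blue, fed over 2.5 h, has a ceiling of 79.2%. Violet, fed over 10 h, drops to 60.8%. Grey's portions, at the start, midway and at 10 h, give 57.4%.

**Partner feed.** Green's partner enters at 0.100 /h of its charge, so during the feed green holds less partner than the charge on which my clock rests. With less partner, the way back at 22.6 /h takes a larger share of what is caught. Green's clock is therefore slower than the one I reckoned, and I put no figure on it. I only place green's ceiling below ochre's 82.7%.

**The forecast.** It names ochre and gives blue 63.8%, grey 47.5%, green 59%, ochre 66% and violet 49.5%, on the ground that “late-fed substrate runs out of time”. Its ochre figure is lower than my ceiling, and my reckoning gives ceilings, not yields.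

**The result.** Ochre leads with 67.5%, ahead of blue at 64.6%, green at 59.7%, violet at 50.5% and grey at 48.2%. At 12.0 h, grey still holds 42.6% as open intermediate. Grey's target is 0.840 of its ceiling. A neighbour of grey charged with 0.0013 M of second catalyst stretches the clock to 26.3 h. Its ceiling is then 22.5%, and the same fraction of that is 18.9%. That neighbour gives 18.7% target, with 68.9% still open intermediate.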